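The earlier runs and the new flask stem from a simulated flask from invented constants; the scatter is artificial.

X is the fork. E goes to X, and X goes on to D, or with Q to Z. The end of this flask therefore depends on which road the X takes.

| flask | E | L | remark | time |
|---|---|---|---|---|
| gamma | 0.15 M | 0.158 M | the very flask that is asked about, followed so far |  |
| flask | 0.15 M | 0.158 M |  | 8.0 min |

gamma run (percent of the E charged)

| time / s | Z / % | D / % | E / % | X / % |
|---|---|---|---|---|
| 10.0 | 0.1 | 3.5 | 54.8 | 41.4 |
| 15.0 | 1.1 | 4.5 | 40.2 | 52.0 |
| 25.0 | 1.9 | 11.1 | 23.1 | 64.8 |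
| 40.0 | 5.9 | 20.2 | 9.3 | 63.3 |
| 60.0 | 9.7 | 32.8 | 3.0 | 55.3 |
| 80.0 | 12.2 | 43.3 | 0.7 | 44.9 |
| 90.0 | 13.8 | 46.4 | 0.8 | 39.3 |

(scatter of a reading: 0.5 percentage points)

- on the list of suspects stand: L -> Q; 2 Q -> G; E -> X; X -> D; X + Q -> Z

- the species that holds most of what was charged as E, at 8.0 min (E / X / D / Z)
- the largest share itself, whichever of these holds it, in percent of the E charged

I read the table row against row. D over D plus Z is my fork share, the selectivity to D. The last row, at 90.0 s, gives 77.1%. The row at 40.0 s gives 77.4%, so the reading stands still within the scatter.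

But the last row still holds 39.3% of X. The X column falls from 55.3% to 39.3% over the last rows. I read that as 0.0114 s⁻¹, which leaves 0.464% at 8.0 min. So hardly any of that X stands then.

Now I solve both ends. If that X forks like the earlier X, D ends at 76.7% and Z at 22.8%, less than D. If the whole of it takes the D road, D ends at 85.7%. I commit to D, between these two.

The forecast says D at 78%, which is 1.3 percentage points above my lower end. Its ground is: “If L depletes slowly, Q falls somewhat and D gains a little”.

The flask gives D at 80.1%, and the forecast stands.

    L → Q (k = 0.0530 s⁻¹)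
    2 Q → G (k = 0.0370 L mol⁻¹ s⁻¹)
    E → X (k = 0.0590 s⁻¹)
    X → D (k = 0.0100 s⁻¹)
    X + Q → Z (k = 0.0310 L mol⁻¹ s⁻¹)

In this flask cQ falls from 0.105 M at 0.800 min to 0.0227 M at 8.00 min. The fork share of what stood as X or E in the last row comes to 84.0%, higher than the 77.1% read before. Counted from the flask's 80.1%, not from the forecast's 78%, D has moved 5 points at 0.0984 M of L and at 0.238 M of L. The neighbour charged with 0.27 M of L holds D at 73.4% and Z at 26.1%, a fork share of 73.7%, lower than 77.1%.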